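**Retrosynthetic overview**

1. Numbering: ten-membered ring C1 (hemiketal) to C10 (CHMe), with C4 (C–Me, ether), C5=C6, C7, C8 (acyloxy CH); lactone O–C12(=O)–C11=C7, C13 = CH2O on C11. The feature the route rests on is the oxolane O–C1–C2–C3–C4 (methyl on C4, oxygen on C1) set in the ten-membered ring: it is a 2-methylfuran that has taken carbon at C4 and an oxygen nucleophile at C1.
2. Key disconnection: C4–C5 (closes the ten-membered ring) and C1–OMe, by palladium-catalysed dearomative carbopalladation of the furan in 14 with capture of the allylpalladium by methanol.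
3. Precursor 14 comes from enynoic acid 13 by anti iodolactonisation. The tetrasubstituted C7=C11 alkene comes from ynoate 6 by anti diiodination, then Sonogashira coupling (C6) and Stille coupling (C13).
4. C8 is set by catalytic asymmetric alkynylation of aldehyde 3, C10 by organocatalytic Friedel–Crafts addition of 2-methylfuran to crotonaldehyde.
5. Ring order: furan (from 1), butenolide (step 9), ten-membered ring with the furan turned into the oxygen bridge (step 10). Then diimide, acid deprotection, C13 acetate, C8 ester, desilylation.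

Key step: step 10

**Remarks**

- The C5 halide is carried as iodide, not bromide: the (E)-halomethylene unit has to be made by anti halolactonisation with the 2,5-dialkylfuran present, which should tolerate I2/NaHCO3 but not electrophilic bromine; the C–I bond also adds to zerovalent palladium more readily.
- The ligand antipodes in steps 1 and 2 are those expected, by analogy with related additions, to give (10R) and (8S); should the sense be opposite, the mirror-image ligand is used.
- Descriptors at C1 change between 18 (1R) and 19 (1S) only through CIP priorities; the spatial arrangement is the same.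

**Route**

Step 1
Reactants: 1 2-methylfuran; 2 (E)-crotonaldehyde
Product: 3 (3R)-3-(5-methylfuran-2-yl)butanal
Conditions: (2S,5S)-5-benzyl-2-tert-butyl-3-methylimidazolidin-4-one·TFA (20 mol %), CH2Cl2/i-PrOH, −50 °C
Reagents that add atoms: none
Why: Iminium-catalysed Friedel–Crafts conjugate addition of the free furan α-carbon to the enal; the benzyl group of the catalyst shields one face of the (E)-iminium ion, so C10 is expected as (R) by analogy with the indole and pyrrole additions of this catalyst.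

Step 2
Reactants: 3 (3R)-3-(5-methylfuran-2-yl)butanal; 4 methyl propiolate
Product: 5 methyl (4S,6R)-4-hydroxy-6-(5-methylfuran-2-yl)hept-2-ynoate
Conditions: Me2Zn, (R,R)-ProPhenol (10 mol %), Ph3PO (20 mol %), toluene, 4 °C, slow addition of 3; aq. NH4Cl
Reagents that add atoms: none
Why: Catalytic asymmetric alkynylation (zinc alkynylide addition under a dinuclear zinc–ProPhenol catalyst); the ligand controls the aldehyde face and sets C8 as (S) independently of the remote C10 centre, and slow addition limits aldol self-condensation.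

Step 3
Reactants: 5 methyl (4S,6R)-4-hydroxy-6-(5-methylfuran-2-yl)hept-2-ynoate
Product: 6 methyl (4S,6R)-4-[(tert-butyldimethylsilyl)oxy]-6-(5-methylfuran-2-yl)hept-2-ynoate
Conditions: TBSOTf, 2,6-lutidine, CH2Cl2, −78 °C
Reagents that add atoms: tert-butyldimethylsilyl triflate CC(C)(C)[Si](C)(C)OS(=O)(=O)C(F)(F)F
Why: Silylation of the propargylic alcohol with a silyl triflate and a non-nucleophilic base, which avoids conjugate addition of an amine to the ynoate.

Step 4
Reactants: 6 methyl (4S,6R)-4-[(tert-butyldimethylsilyl)oxy]-6-(5-methylfuran-2-yl)hept-2-ynoate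
Product: 7 methyl (2E,4S,6R)-4-[(tert-butyldimethylsilyl)oxy]-2,3-diiodo-6-(5-methylfuran-2-yl)hept-2-enoate
Conditions: I2 (1.5 equiv), NaI (0.3 equiv), MeCN, 23 °C, dark; aq. Na2S2O3
Reagents that add atoms: iodine II
Why: Iodide-assisted anti addition of iodine to the electron-poor alkyne should give the thermodynamically favoured (E)-2,3-diiodoacrylate, with the C7 iodine cis to the ester and the C11 iodine cis to C8; iodine without an activator should not iodinate the 2,5-dialkylfuran.

Step 5
Reactants: 7 methyl (2E,4S,6R)-4-[(tert-butyldimethylsilyl)oxy]-2,3-diiodo-6-(5-methylfuran-2-yl)hept-2-enoate; 8 (trimethylsilyl)acetylene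
Product: 9 methyl (2Z,4S,6R)-4-[(tert-butyldimethylsilyl)oxy]-2-iodo-6-(5-methylfuran-2-yl)-3-[(trimethylsilyl)ethynyl]hept-2-enoate
Conditions: PdCl2(PPh3)2 (5 mol %), CuI (10 mol %), i-Pr2NH, THF, 0 → 23 °C
Reagents that add atoms: none
Why: Sonogashira coupling at the β-iodide, which as a vinylogous acyl iodide should add to zerovalent palladium faster than the α-iodide (as in couplings of 2,3-dihaloacrylates and 3,4-dihalobutenolides), with retention of the alkene geometry.

Step 6
Reactants: 9 methyl (2Z,4S,6R)-4-[(tert-butyldimethylsilyl)oxy]-2-iodo-6-(5-methylfuran-2-yl)-3-[(trimethylsilyl)ethynyl]hept-2-enoate; 10 (tributylstannyl)methanol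
Product: 11 methyl (2E,4S,6R)-4-[(tert-butyldimethylsilyl)oxy]-2-(hydroxymethyl)-6-(5-methylfuran-2-yl)-3-[(trimethylsilyl)ethynyl]hept-2-enoate
Conditions: Pd(PPh3)4 (10 mol %), 1,4-dioxane, 90 °C
Reagents that add atoms: none
Why: Stille coupling of the α-iodoacrylate with the hydroxymethylstannane (the α-oxygenated group transfers in preference to butyl) installs C13 cis to C8 with retention.

Step 7
Reactants: 11 methyl (2E,4S,6R)-4-[(tert-butyldimethylsilyl)oxy]-2-(hydroxymethyl)-6-(5-methylfuran-2-yl)-3-[(trimethylsilyl)ethynyl]hept-2-enoate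
Product: 12 methyl (2E,4S,6R)-4-[(tert-butyldimethylsilyl)oxy]-2-{[(tert-butyldimethylsilyl)oxy]methyl}-6-(5-methylfuran-2-yl)-3-[(trimethylsilyl)ethynyl]hept-2-enoate
Conditions: TBSCl, imidazole, DMF, 23 °C
Reagents that add atoms: tert-butyldimethylsilyl chloride CC(C)(C)[Si](C)(C)Cl
Why: Standard silylation of the primary allylic alcohol.

Step 8
Reactants: 12 methyl (2E,4S,6R)-4-[(tert-butyldimethylsilyl)oxy]-2-{[(tert-butyldimethylsilyl)oxy]methyl}-6-(5-methylfuran-2-yl)-3-[(trimethylsilyl)ethynyl]hept-2-enoate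
Product: 13 (2E,4S,6R)-4-[(tert-butyldimethylsilyl)oxy]-2-{[(tert-butyldimethylsilyl)oxy]methyl}-3-ethynyl-6-(5-methylfuran-2-yl)hept-2-enoic acid
Conditions: LiOH·H2O, THF/MeOH/H2O, 23 °C; 1 M HCl to pH 4
Reagents that add atoms: lithium hydroxide [Li+].[OH-]
Why: Saponification of the methyl ester with concomitant protodesilylation of the alkynylsilane; the silyl ethers should tolerate hydroxide at room temperature.

Step 9
Reactants: 13 (2E,4S,6R)-4-[(tert-butyldimethylsilyl)oxy]-2-{[(tert-butyldimethylsilyl)oxy]methyl}-3-ethynyl-6-(5-methylfuran-2-yl)hept-2-enoic acid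
Product: 14 (5E)-3-{[(tert-butyldimethylsilyl)oxy]methyl}-4-[(1S,3R)-1-[(tert-butyldimethylsilyl)oxy]-3-(5-methylfuran-2-yl)butyl]-5-(iodomethylidene)furan-2(5H)-one
Conditions: I2 (2 equiv), NaHCO3, MeCN, 0 °C, dark; aq. Na2S2O3
Reagents that add atoms: iodine II
Why: Iodolactonisation by 5-exo-dig anti addition of carboxylate and iodine across the terminal alkyne (Markovnikov attack at internal C6) should give the (E)-iodomethylene butenolide with iodine cis to C7; the product is kept from light to avoid E to Z isomerisation.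

Step 10
Reactants: 14 (5E)-3-{[(tert-butyldimethylsilyl)oxy]methyl}-4-[(1S,3R)-1-[(tert-butyldimethylsilyl)oxy]-3-(5-methylfuran-2-yl)butyl]-5-(iodomethylidene)furan-2(5H)-one; 15 methanol
Product: 18 (1R,4R,5E,8S,10R)-8,13-bis[(tert-butyldimethylsilyl)oxy]-1-methoxy-1,4-epoxygermacra-2,5,7(11)-trien-12,6-olide, via alkenylpalladium iodide 16 (not isolated), via allylpalladium iodide 17 (not isolated)
Conditions: Pd(PPh3)4 (20 mol %), Ag2CO3 (2 equiv), MeOH/1,4-dioxane 1:4, 0.002 M, slow addition of 14, 70 °C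
Reagents that add atoms: none
Why: Proposed new method: zerovalent palladium inserts into the C5–I bond with retention (16), the alkenylpalladium, made cationic by Ag2CO3, adds syn across furan C4=C3 with carbon going to the methyl-bearing α-carbon C4 and palladium to C3 (17), and the oxygen-stabilised allylpalladium over C3–C2–C1, which has no β-hydrogen on quaternary C4, is captured by methanol at C1 anti to palladium; the closest known reaction is the palladium-catalysed dearomative Heck spirocyclisation of 2-substituted furans with alcohol capture at the far α-carbon (2,5-difunctionalisation), known only for small rings. The one ring closed is the ten-membered carbocycle C1–C10, formed through the C4–C5 bond as an endo-type macrocyclic carbopalladation in which the furan becomes the 1,4-oxygen bridge, and rehybridisation of both furan α-carbons to sp3 should ease the strain. C4 is set by the furan face that C5 can reach: allylic 1,3-strain about C1–C10 keeps C10–H in the furan plane beside C2–H, so the (10R) centre sends the C9 chain over one face only, and delivery of C5 across that face gives (4R). C1 follows from anti attack of methanol, which puts C10 on the same side of the new dihydrofuran as C5, the only arrangement a six-atom bridge allows. The step needs site selectivity for C4 over C1 (seven-membered spiro closure) and C3: C1 carries the branched C10 and would become a congested spiro centre next to the planar dienyl lactone, C4 carries only methyl, and addition at C3 would forfeit the oxygen-stabilised allyl. The C5=C6 geometry is carried in from 14.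

Step 11
Reactants: 18 (1R,4R,5E,8S,10R)-8,13-bis[(tert-butyldimethylsilyl)oxy]-1-methoxy-1,4-epoxygermacra-2,5,7(11)-trien-12,6-olide
Product: 19 (1S,4R,5E,8S,10R)-8,13-bis[(tert-butyldimethylsilyl)oxy]-1-methoxy-1,4-epoxygermacra-5,7(11)-dien-12,6-olide
Conditions: 2-nitrobenzenesulfonylhydrazide, Et3N, CH2Cl2, 23 °C
Reagents that add atoms: none
Why: Diimide reduction; the strained cis-disubstituted C2=C3 bond should react well before the tri- and tetrasubstituted conjugated C5=C6 and C7=C11 bonds, and ketal, lactone and silyl ethers are inert.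

Step 12
Reactants: 19 (1S,4R,5E,8S,10R)-8,13-bis[(tert-butyldimethylsilyl)oxy]-1-methoxy-1,4-epoxygermacra-5,7(11)-dien-12,6-olide
Product: 20 (1S,4R,5E,8S,10R)-1,8,13-trihydroxy-1,4-epoxygermacra-5,7(11)-dien-12,6-olide
Conditions: 48% aq. HF, MeCN, 0 → 23 °C
Reagents that add atoms: water O
Why: Aqueous HF cleaves both silyl ethers and, through the bridgehead oxocarbenium ion, exchanges the methyl ketal for the hemiketal; C1 cannot invert because the oxygen bridge to C4 fixes it.

Step 13
Reactants: 20 (1S,4R,5E,8S,10R)-1,8,13-trihydroxy-1,4-epoxygermacra-5,7(11)-dien-12,6-olide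
Product: 21 (1S,4R,5E,8S,10R)-13-acetoxy-1,8-dihydroxy-1,4-epoxygermacra-5,7(11)-dien-12,6-olide
Conditions: Ac2O (1.1 equiv), 2,4,6-collidine, CH2Cl2, −20 °C
Reagents that add atoms: acetic anhydride CC(=O)OC(C)=O
Why: Selective acylation; the primary allylic C13 hydroxyl should react much faster than the hindered secondary C8 hydroxyl and the tertiary hemiketal hydroxyl with one equivalent of anhydride at low temperature.

Step 14
Reactants: 22 (tert-butyldimethylsilyloxy)acetaldehyde; 23 ethyl 2-(triphenylphosphoranylidene)propanoate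
Product: 24 ethyl (E)-4-[(tert-butyldimethylsilyl)oxy]-2-methylbut-2-enoate
Conditions: CH2Cl2, 23 °C
Reagents that add atoms: none
Why: Wittig olefination with the stabilised α-branched ylide should give the (E)-trisubstituted enoate.

Step 15
Reactants: 24 ethyl (E)-4-[(tert-butyldimethylsilyl)oxy]-2-methylbut-2-enoate
Product: 25 (E)-4-[(tert-butyldimethylsilyl)oxy]-2-methylbut-2-enoic acid
Conditions: LiOH·H2O, THF/H2O, 23 °C; 1 M HCl to pH 3
Reagents that add atoms: lithium hydroxide [Li+].[OH-]
Why: Saponification of the ethyl ester; the primary silyl ether should survive LiOH at room temperature.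

Step 16
Reactants: 21 (1S,4R,5E,8S,10R)-13-acetoxy-1,8-dihydroxy-1,4-epoxygermacra-5,7(11)-dien-12,6-olide; 25 (E)-4-[(tert-butyldimethylsilyl)oxy]-2-methylbut-2-enoic acid
Product: 27 (1S,4R,5E,8S,10R)-13-acetoxy-8-{(E)-4-[(tert-butyldimethylsilyl)oxy]-2-methylbut-2-enoyloxy}-1-hydroxy-1,4-epoxygermacra-5,7(11)-dien-12,6-olide, via mixed anhydride 26 (not isolated)
Conditions: 2,4,6-trichlorobenzoyl chloride, Et3N, THF; then 21, DMAP, toluene, 23 °C
Reagents that add atoms: none
Why: Yamaguchi esterification; the mixed anhydride acylates the hindered secondary allylic C8 hydroxyl under DMAP catalysis while the tertiary hemiketal hydroxyl stays free, and C8 keeps its configuration because its C–O bond is not broken.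

Step 17
Reactants: 27 (1S,4R,5E,8S,10R)-13-acetoxy-8-{(E)-4-[(tert-butyldimethylsilyl)oxy]-2-methylbut-2-enoyloxy}-1-hydroxy-1,4-epoxygermacra-5,7(11)-dien-12,6-olide
Product: 28 (1S,4R,5E,8S,10R)-13-acetoxy-1-hydroxy-8-[(E)-4-hydroxy-2-methylbut-2-enoyloxy]-1,4-epoxygermacra-5,7(11)-dien-12,6-olide (CNP0154520.1)
Conditions: HF·pyridine, pyridine, THF, 0 → 23 °C
Reagents that add atoms: none
Why: Buffered fluoride desilylation of the primary allylic silyl ether, which should leave the acetate, the two esters, the enol lactone and the hemiketal untouched.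

**Compound list**

1 | 2-methylfuran | Cc1ccco1 | starting material
2 | (E)-crotonaldehyde | C/C=C/C=O | starting material
3 | (3R)-3-(5-methylfuran-2-yl)butanal | O=CC[C@@H](C)c1ccc(C)o1 | intermediate
4 | methyl propiolate | C#CC(=O)OC | starting material
5 | methyl (4S,6R)-4-hydroxy-6-(5-methylfuran-2-yl)hept-2-ynoate | COC(=O)C#C[C@@H](O)C[C@@H](C)c1ccc(C)o1 | intermediate
6 | methyl (4S,6R)-4-[(tert-butyldimethylsilyl)oxy]-6-(5-methylfuran-2-yl)hept-2-ynoate | COC(=O)C#C[C@@H](O[Si](C)(C)C(C)(C)C)C[C@@H](C)c1ccc(C)o1 | intermediate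
7 | methyl (2E,4S,6R)-4-[(tert-butyldimethylsilyl)oxy]-2,3-diiodo-6-(5-methylfuran-2-yl)hept-2-enoate | COC(=O)/C(I)=C(\I)[C@@H](O[Si](C)(C)C(C)(C)C)C[C@@H](C)c1ccc(C)o1 | intermediate
8 | (trimethylsilyl)acetylene | C#C[Si](C)(C)C | starting material
9 | methyl (2Z,4S,6R)-4-[(tert-butyldimethylsilyl)oxy]-2-iodo-6-(5-methylfuran-2-yl)-3-[(trimethylsilyl)ethynyl]hept-2-enoate | COC(=O)/C(I)=C(\C#C[Si](C)(C)C)[C@@H](O[Si](C)(C)C(C)(C)C)C[C@@H](C)c1ccc(C)o1 | intermediate
10 | (tributylstannyl)methanol | CCCC[Sn](CCCC)(CCCC)CO | starting material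
11 | methyl (2E,4S,6R)-4-[(tert-butyldimethylsilyl)oxy]-2-(hydroxymethyl)-6-(5-methylfuran-2-yl)-3-[(trimethylsilyl)ethynyl]hept-2-enoate | COC(=O)/C(CO)=C(\C#C[Si](C)(C)C)[C@@H](O[Si](C)(C)C(C)(C)C)C[C@@H](C)c1ccc(C)o1 | intermediate
12 | methyl (2E,4S,6R)-4-[(tert-butyldimethylsilyl)oxy]-2-{[(tert-butyldimethylsilyl)oxy]methyl}-6-(5-methylfuran-2-yl)-3-[(trimethylsilyl)ethynyl]hept-2-enoate | COC(=O)/C(CO[Si](C)(C)C(C)(C)C)=C(\C#C[Si](C)(C)C)[C@@H](O[Si](C)(C)C(C)(C)C)C[C@@H](C)c1ccc(C)o1 | intermediate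
13 | (2E,4S,6R)-4-[(tert-butyldimethylsilyl)oxy]-2-{[(tert-butyldimethylsilyl)oxy]methyl}-3-ethynyl-6-(5-methylfuran-2-yl)hept-2-enoic acid | OC(=O)/C(CO[Si](C)(C)C(C)(C)C)=C(\C#C)[C@@H](O[Si](C)(C)C(C)(C)C)C[C@@H](C)c1ccc(C)o1 | intermediate
14 | (5E)-3-{[(tert-butyldimethylsilyl)oxy]methyl}-4-[(1S,3R)-1-[(tert-butyldimethylsilyl)oxy]-3-(5-methylfuran-2-yl)butyl]-5-(iodomethylidene)furan-2(5H)-one | CC(C)(C)[Si](C)(C)OCC1=C(/C(=C\I)OC1=O)[C@@H](O[Si](C)(C)C(C)(C)C)C[C@@H](C)c2ccc(C)o2 | intermediate
15 | methanol | CO | starting material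
16 | (E)-alkenylpalladium iodide from oxidative addition of 14 at C5 (PPh3 ligands not drawn) | CC(C)(C)[Si](C)(C)OCC1=C(/C(=C\[Pd]I)OC1=O)[C@@H](O[Si](C)(C)C(C)(C)C)C[C@@H](C)c2ccc(C)o2 | intermediate (not isolated)
17 | ring-closed allylpalladium iodide after C4–C5 bond formation, drawn with palladium on C3 syn to C5 (PPh3 ligands not drawn) | CC(C)(C)[Si](C)(C)OCC1=C2/C(=C\[C@@]3(C)[C@@H]([Pd]I)C=C(O3)[C@H](C)C[C@@H]2O[Si](C)(C)C(C)(C)C)OC1=O | intermediate (not isolated)
18 | (1R,4R,5E,8S,10R)-8,13-bis[(tert-butyldimethylsilyl)oxy]-1-methoxy-1,4-epoxygermacra-2,5,7(11)-trien-12,6-olide | CC(C)(C)[Si](C)(C)OCC1=C2/C(=C\[C@@]3(C)C=C[C@](OC)(O3)[C@H](C)C[C@@H]2O[Si](C)(C)C(C)(C)C)OC1=O | intermediate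
19 | (1S,4R,5E,8S,10R)-8,13-bis[(tert-butyldimethylsilyl)oxy]-1-methoxy-1,4-epoxygermacra-5,7(11)-dien-12,6-olide | CC(C)(C)[Si](C)(C)OCC1=C2/C(=C\[C@@]3(C)CC[C@](OC)(O3)[C@H](C)C[C@@H]2O[Si](C)(C)C(C)(C)C)OC1=O | intermediate
20 | (1S,4R,5E,8S,10R)-1,8,13-trihydroxy-1,4-epoxygermacra-5,7(11)-dien-12,6-olide | OCC1=C2/C(=C\[C@@]3(C)CC[C@](O)(O3)[C@H](C)C[C@@H]2O)OC1=O | intermediate
21 | (1S,4R,5E,8S,10R)-13-acetoxy-1,8-dihydroxy-1,4-epoxygermacra-5,7(11)-dien-12,6-olide | CC(=O)OCC1=C2/C(=C\[C@@]3(C)CC[C@](O)(O3)[C@H](C)C[C@@H]2O)OC1=O | intermediate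
22 | (tert-butyldimethylsilyloxy)acetaldehyde | O=CCO[Si](C)(C)C(C)(C)C | starting material
23 | ethyl 2-(triphenylphosphoranylidene)propanoate | CCOC(=O)C(C)=P(c1ccccc1)(c1ccccc1)c1ccccc1 | starting material
24 | ethyl (E)-4-[(tert-butyldimethylsilyl)oxy]-2-methylbut-2-enoate | CCOC(=O)/C(C)=C/CO[Si](C)(C)C(C)(C)C | intermediate
25 | (E)-4-[(tert-butyldimethylsilyl)oxy]-2-methylbut-2-enoic acid | OC(=O)/C(C)=C/CO[Si](C)(C)C(C)(C)C | intermediate
26 | (E)-4-[(tert-butyldimethylsilyl)oxy]-2-methylbut-2-enoic 2,4,6-trichlorobenzoic anhydride | CC(C)(C)[Si](C)(C)OC/C=C(\C)C(=O)OC(=O)c1c(Cl)cc(Cl)cc1Cl | intermediate (not isolated)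
27 | (1S,4R,5E,8S,10R)-13-acetoxy-8-{(E)-4-[(tert-butyldimethylsilyl)oxy]-2-methylbut-2-enoyloxy}-1-hydroxy-1,4-epoxygermacra-5,7(11)-dien-12,6-olide | CC(=O)OCC1=C2/C(=C\[C@@]3(C)CC[C@](O)(O3)[C@H](C)C[C@@H]2OC(=O)/C(C)=C/CO[Si](C)(C)C(C)(C)C)OC1=O | intermediate
28 | (1S,4R,5E,8S,10R)-13-acetoxy-1-hydroxy-8-[(E)-4-hydroxy-2-methylbut-2-enoyloxy]-1,4-epoxygermacra-5,7(11)-dien-12,6-olide (CNP0154520.1) | CC(=O)OCC1=C2/C(=C\[C@@]3(C)CC[C@](O)(O3)[C@H](C)C[C@@H]2OC(=O)/C(C)=C/CO)OC1=O | target

**Step count**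

Total step count: 17. Longest linear sequence: 15 steps (steps 1–13, 16 and 17); steps 14 and 15 make the side-chain acid 25.

**Steps most likely to fail**

1. Step 10 (key step). The alkenylpalladium may close at C1 to a seven-membered spiro ring instead of at C4, may be reduced by hydride transfer from methoxide, the allylpalladium may lose hydrogen from C10 instead of accepting methanol, or the wrong furan face may be used. Fallback with known chemistry, setting out from 14: oxidative opening of the 2,5-dialkylfuran with mCPBA (CH2Cl2, 0 °C) would give the cis-enedione F1. Conjugate reduction with Zn in AcOH/THF would give the 1,4-diketone F2. An intramolecular Nozaki–Hiyama–Kishi reaction (CrCl2, catalytic NiCl2, DMF, high dilution) would add the C5 alkenylchromium to the C4 methyl ketone, the less hindered of the two carbonyls, and the tertiary alkoxide would close onto the C1 ketone to give the bridged hemiketal bis-silyl ether F3; C4 then rests on macrocyclic control. Aqueous HF in MeCN would convert F3 into 20, where the route is rejoined.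

2. Step 4. Addition of iodine to the hindered, electron-poor alkyne may be slow or reversible, the furan may be iodinated on long exposure, and in step 5 the diiodide may couple at the wrong iodide or lose iodine back to the alkyne under palladium. Fallback, setting out from 6: syn-distannylation with hexamethylditin and Pd(PPh3)4 (THF, reflux) would give the (Z)-2,3-bis(trimethylstannyl) ester F4, in which the ester carbon, now cis to C8, is destined to become C13. Stille coupling of the β-stannyl group with (bromoethynyl)trimethylsilane would give the α-stannyl enynoate F5, and iododestannylation (I2, CH2Cl2, 0 °C) the α-iodo enynoate F6. DIBAL-H would reduce the ester to the allylic alcohol F7, and TBSCl/imidazole would give the silyl ether F8. Methoxycarbonylation of the alkenyl iodide (PdCl2(PPh3)2, CO, MeOH, Et3N, DMF) would install C12 cis to the alkyne and return the route to 12.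

3. Step 9. The carboxylate may close 6-endo to an iodopyranone, excess iodine may attack the furan, and iodine may isomerise the (E)-iodomethylene unit to the more stable (Z) form. Fallback, setting out from 13: anti oxymercuration with Hg(O2CCF3)2 (CH2Cl2, −20 °C) followed by aqueous NaCl would give the (E)-chloromercuriomethylene butenolide F9; iododemercuration with one equivalent of I2 at −20 °C, which proceeds with retention, would return the route to 14.

Further compounds
F1 | step 10 | (5E)-3-{[(tert-butyldimethylsilyl)oxy]methyl}-4-[(1S,3R,5Z)-1-[(tert-butyldimethylsilyl)oxy]-3-methyl-4,7-dioxooct-5-en-1-yl]-5-(iodomethylidene)furan-2(5H)-one | CC(C)(C)[Si](C)(C)OCC1=C(/C(=C\I)OC1=O)[C@@H](O[Si](C)(C)C(C)(C)C)C[C@@H](C)C(=O)/C=C\C(C)=O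
F2 | step 10 | (5E)-3-{[(tert-butyldimethylsilyl)oxy]methyl}-4-[(1S,3R)-1-[(tert-butyldimethylsilyl)oxy]-3-methyl-4,7-dioxooctyl]-5-(iodomethylidene)furan-2(5H)-one | CC(C)(C)[Si](C)(C)OCC1=C(/C(=C\I)OC1=O)[C@@H](O[Si](C)(C)C(C)(C)C)C[C@@H](C)C(=O)CCC(C)=O
F3 | step 10 | (1S,4R,5E,8S,10R)-8,13-bis[(tert-butyldimethylsilyl)oxy]-1-hydroxy-1,4-epoxygermacra-5,7(11)-dien-12,6-olide | CC(C)(C)[Si](C)(C)OCC1=C2/C(=C\[C@@]3(C)CC[C@](O)(O3)[C@H](C)C[C@@H]2O[Si](C)(C)C(C)(C)C)OC1=O
F4 | step 4 | methyl (2Z,4S,6R)-4-[(tert-butyldimethylsilyl)oxy]-6-(5-methylfuran-2-yl)-2,3-bis(trimethylstannyl)hept-2-enoate | COC(=O)/C([Sn](C)(C)C)=C(/[Sn](C)(C)C)[C@@H](O[Si](C)(C)C(C)(C)C)C[C@@H](C)c1ccc(C)o1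
F5 | step 4 | methyl (2E,4S,6R)-4-[(tert-butyldimethylsilyl)oxy]-6-(5-methylfuran-2-yl)-3-[(trimethylsilyl)ethynyl]-2-(trimethylstannyl)hept-2-enoate | COC(=O)/C([Sn](C)(C)C)=C(/C#C[Si](C)(C)C)[C@@H](O[Si](C)(C)C(C)(C)C)C[C@@H](C)c1ccc(C)o1
F6 | step 4 | methyl (2E,4S,6R)-4-[(tert-butyldimethylsilyl)oxy]-2-iodo-6-(5-methylfuran-2-yl)-3-[(trimethylsilyl)ethynyl]hept-2-enoate | COC(=O)/C(I)=C(/C#C[Si](C)(C)C)[C@@H](O[Si](C)(C)C(C)(C)C)C[C@@H](C)c1ccc(C)o1
F7 | step 4 | (2E,4S,6R)-4-[(tert-butyldimethylsilyl)oxy]-2-iodo-6-(5-methylfuran-2-yl)-3-[(trimethylsilyl)ethynyl]hept-2-en-1-ol | OC/C(I)=C(/C#C[Si](C)(C)C)[C@@H](O[Si](C)(C)C(C)(C)C)C[C@@H](C)c1ccc(C)o1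
F8 | step 4 | (2E,4S,6R)-1,4-bis[(tert-butyldimethylsilyl)oxy]-2-iodo-6-(5-methylfuran-2-yl)-3-[(trimethylsilyl)ethynyl]hept-2-ene | CC(C)(C)[Si](C)(C)OC/C(I)=C(/C#C[Si](C)(C)C)[C@@H](O[Si](C)(C)C(C)(C)C)C[C@@H](C)c1ccc(C)o1
F9 | step 9 | (5E)-3-{[(tert-butyldimethylsilyl)oxy]methyl}-4-[(1S,3R)-1-[(tert-butyldimethylsilyl)oxy]-3-(5-methylfuran-2-yl)butyl]-5-[(chloromercurio)methylidene]furan-2(5H)-one | CC(C)(C)[Si](C)(C)OCC1=C(/C(=C\[Hg]Cl)OC1=O)[C@@H](O[Si](C)(C)C(C)(C)C)C[C@@H](C)c2ccc(C)o2
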